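**Plan**
Retrosynthesis: the O1–C7a bond of the dihydrofuran is cut first, then C3a–C7a and C4=C5 together (the whole carbocycle), then the C3a–allyl bond, and last C2–C3.
Enabling feature: in the ring C3a–C4–C5–C6–C7–C7a, quaternary C3a and C4 are the α-carbon and formyl carbon of an α-branched aldehyde. C5–C6–C7–C7a is a methoxymethyl ketone whose far end C7a is at the carboxyl level and can shed a methoxy group. With no hydrogen on C3a, the dienone cannot become a phenol.
Forward: crotylboration joins C2–C3. Silylation, hydroboration–oxidation and α-allylation give the branched aldehyde. A Michael (addition–elimination)/aldol annulation with an acylketene acetal builds the dienone ring, and desilylation plus vinylogous transetherification closes the dihydrofuran last.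
Stereochemistry: C2 (R) and C3 (S) come from a catalyst-controlled (Z)-crotylboration (syn adduct = 2,3-cis in the ring). C3a (S) comes from 1,2-induction by C3 in the annulation. The α-centre of the aldehyde does not matter because it is planarised.

Key step: step 7

Remark: locants C2–C7a in all intermediates are those of the benzofuranone target; 1,1-dimethoxyethene, (Z)-crotylboronic acid pinacol ester and (R)-TRIP [(R)-3,3'-bis(2,4,6-triisopropylphenyl)-BINOL hydrogen phosphate] are taken as catalogue items.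

Step 1
Reactants: 1 3,4,5-trimethoxybenzaldehyde; 2 (Z)-crotylboronic acid pinacol ester
Product: 4 (1R,2S)-2-methyl-1-(3,4,5-trimethoxyphenyl)but-3-en-1-ol, via pinacol borate ester 3 (not isolated)
Conditions: (R)-TRIP (5 mol %), PhMe, −30 °C; then aq NaHCO3
Reagents that add atoms: none
Why: Chiral-phosphoric-acid-catalysed crotylboration through a closed Zimmerman–Traxler chair turns the Z geometry into the syn C2/C3 relationship, and (R)-TRIP, hydrogen-bonded to the pseudoaxial boronate oxygen and the formyl hydrogen, should direct attack to the Re face of 1 and so set 1R.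

Step 2
Reactants: 4 (1R,2S)-2-methyl-1-(3,4,5-trimethoxyphenyl)but-3-en-1-ol
Product: 5 tert-butyl(dimethyl){[(1R,2S)-2-methyl-1-(3,4,5-trimethoxyphenyl)but-3-en-1-yl]oxy}silane
Conditions: TBSCl, imidazole, DMF, rt
Reagents that add atoms: tert-butyldimethylsilyl chloride, CC(C)(C)[Si](C)(C)Cl
Why: Standard imidazole-mediated silylation masks the C2 hydroxyl, which would otherwise form a lactol with the later aldehyde, as an ether that tolerates LDA, borane, buffered acid and cold silyl triflate.

Step 3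
Reactants: 5 tert-butyl(dimethyl){[(1R,2S)-2-methyl-1-(3,4,5-trimethoxyphenyl)but-3-en-1-yl]oxy}silane
Product: 7 (3S,4R)-4-(tert-butyldimethylsilyloxy)-3-methyl-4-(3,4,5-trimethoxyphenyl)butan-1-ol, via B-alkyl-9-BBN adduct 6 (not isolated)
Conditions: 9-BBN, THF, 0 °C → rt; then NaOH, H2O2, 0 °C → rt
Reagents that add atoms: 9-BBN, C12CCCC(CCC1)B2 (kept only in 6); hydrogen peroxide, OO (hydroxyl oxygen of 7)
Why: Anti-Markovnikov hydroboration–oxidation with the bulky 9-BBN places boron only on the terminal carbon (future C4) and touches no stereocentre.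

Step 4
Reactants: 7 (3S,4R)-4-(tert-butyldimethylsilyloxy)-3-methyl-4-(3,4,5-trimethoxyphenyl)butan-1-ol
Product: 8 (3S,4R)-4-(tert-butyldimethylsilyloxy)-3-methyl-4-(3,4,5-trimethoxyphenyl)butanal
Conditions: TEMPO (10 mol %), PhI(OAc)2, CH2Cl2, rt
Reagents that add atoms: none
Why: The oxoammonium (TEMPO/PhI(OAc)2) oxidation stops at the aldehyde, spares the silyl ether and the electron-rich arene, and cannot epimerise C3, which is β to the carbonyl.

Step 5
Reactants: 8 (3S,4R)-4-(tert-butyldimethylsilyloxy)-3-methyl-4-(3,4,5-trimethoxyphenyl)butanal; 9 allyl bromide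
Product: 12 (3S,4R)-2-allyl-4-(tert-butyldimethylsilyloxy)-3-methyl-4-(3,4,5-trimethoxyphenyl)butanal (both C2 epimers), via N-cyclohexyl aldimine 10 (not isolated), via allylated aldimine 11 (not isolated)
Conditions: c-HexNH2, 4 Å MS, Et2O, rt; LDA, THF, −78 → 0 °C, then 9, −78 °C → rt; AcOH/NaOAc/H2O (pH 4.5), rt
Reagents that add atoms: cyclohexylamine, NC1CCCCC1 (kept only in 10 and 11); water, O (carbonyl oxygen of 12)
Why: Stork metalloenamine alkylation (LDA deprotonation of aldimine 10, C-allylation, mild hydrolysis) gives mono-allylation where the free aldehyde enolate would self-condense, and the uncontrolled new α-centre is harmless because step 7 planarises it.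

Step 6
Reactants: 13 methoxyacetyl chloride; 14 1,1-dimethoxyethene
Product: 15 1,4,4-trimethoxybut-3-en-2-one
Conditions: pyridine, CH2Cl2, 0 °C → rt; bulb-to-bulb distillation
Reagents that add atoms: none
Why: C-acylation of a ketene acetal by an acid chloride, in which the CH2 terminus attacks the acylpyridinium ion and pyridine deprotonates the dialkoxycarbenium ion, gives the push–pull enone without a Lewis acid that would decarbonylate the methoxyacetyl cation.

Step 7
Reactants: 12 (3S,4R)-2-allyl-4-(tert-butyldimethylsilyloxy)-3-methyl-4-(3,4,5-trimethoxyphenyl)butanal (both C2 epimers); 15 1,4,4-trimethoxybut-3-en-2-one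
Product: 20 (4S)-4-allyl-4-[(1R,2S)-1-(tert-butyldimethylsilyloxy)-1-(3,4,5-trimethoxyphenyl)propan-2-yl]-2,5-dimethoxycyclohexa-2,5-dien-1-one, via pyrrolidine enamine 16 (not isolated), via O-silylated acceptor triflate 17 (not isolated), via iminium triflate 18 (not isolated), via keto aldehyde 19 (not isolated)
Conditions: (i) 12, pyrrolidine, 4 Å MS, PhMe, rt, evaporate; (ii) 15, TMSOTf, CH2Cl2, −78 °C, then 16, −78 → −20 °C; (iii) AcOH/NaOAc/H2O, THF, 55 °C
Reagents that add atoms: pyrrolidine, C1CCNC1 (kept only in 16 and 18); trimethylsilyl triflate, C[Si](C)(C)OS(=O)(=O)C(F)(F)F (kept only in 17 and 18); water, O (formyl oxygen of 19 only)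
Why: Proposed new method: a neutral enamine is not expected to attack a β-carbon that carries two methoxy donors, so 15 is first O-silylated to the allyl cation 17, which enamine 16 should intercept at C7a; expulsion of MeOSiMe3 completes the addition–elimination, forges C3a–C7a with the quaternary centre and leaves iminium triflate 18 without free methoxide (no deformylation) or free amine (no aminolysis of the vinylogous ester). In the aqueous acetate buffer 18 is hydrolysed to keto aldehyde 19, whose only enolisable position is C5 (C3a is quaternary, C7 vinylic); pyrrolidinium acetate then mediates a 6-(enolendo)-exo-trig aldol addition of C5 to C4 and dehydration to C4=C5, and the easily rotating push–pull C7=C7a bond lets both geometrical isomers reach the ring. The closest known reaction types are the Stork enamine Robinson annulation of α-branched aldehydes with vinyl ketones to 4,4-disubstituted cyclohexenones and the Lewis-acid-mediated [3+3] cyclocondensation in which silyl enol ethers displace methoxide from 3,3-dimethoxy enones before an aldol closure. C3a is set by 1,2-induction from C3: with C3–H held near the enamine plane facing C4–H (allylic strain), the silyloxybenzyl group covers one face, and attack on the other face, past the methyl group, gives 3aS. Since the allylic-strain partner in the E-enamine is only hydrogen the bias may be moderate; the low temperature allowed by the cationic acceptor should sharpen it, and the C3a epimer is to be removed by chromatography at 20. Site selectivity for C7a over C6 rests on reversibility (only the C7a adduct can lose methoxide), and 20 cannot aromatise because C3a bears no hydrogen.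

Step 8
Reactants: 20 (4S)-4-allyl-4-[(1R,2S)-1-(tert-butyldimethylsilyloxy)-1-(3,4,5-trimethoxyphenyl)propan-2-yl]-2,5-dimethoxycyclohexa-2,5-dien-1-one
Product: 21 (4S)-4-allyl-4-[(1R,2S)-1-hydroxy-1-(3,4,5-trimethoxyphenyl)propan-2-yl]-2,5-dimethoxycyclohexa-2,5-dien-1-one
Conditions: TBAF/AcOH (1:1), THF, rt
Reagents that add atoms: none
Why: Fluoride-induced Si–O cleavage, buffered with acetic acid to stay near neutral, frees the C2 hydroxyl without ionising the benzylic position or disturbing the dienone and its vinylogous ester.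

Step 9
Reactants: 21 (4S)-4-allyl-4-[(1R,2S)-1-hydroxy-1-(3,4,5-trimethoxyphenyl)propan-2-yl]-2,5-dimethoxycyclohexa-2,5-dien-1-one
Product: 22 (2R,3S,3aS)-3a-allyl-5-methoxy-3-methyl-2-(3,4,5-trimethoxyphenyl)-3,3a-dihydro-1-benzofuran-6(2H)-one (CNP0197140.1)
Conditions: PPTS (10 mol %), 5 Å MS, PhMe, 60 °C
Reagents that add atoms: none
Why: Acid-catalysed vinylogous transetherification (5-exo-trig attack of the C2 hydroxyl on C7a of the protonated β-methoxy enone, then loss of methanol into the sieves) closes the dihydrofuran without breaking any bond at C2, C3 or C3a, and any reversible oxa-Michael adduct at C4 drains back through 21 because only the C7a pathway expels methanol.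

**Compound list**
1 | 3,4,5-trimethoxybenzaldehyde | COc1cc(C=O)cc(OC)c1OC | starting material
2 | (Z)-crotylboronic acid pinacol ester, 2-[(2Z)-but-2-en-1-yl]-4,4,5,5-tetramethyl-1,3,2-dioxaborolane | C/C=C\CB1OC(C)(C)C(C)(C)O1 | starting material
3 | 2-{[(1R,2S)-2-methyl-1-(3,4,5-trimethoxyphenyl)but-3-en-1-yl]oxy}-4,4,5,5-tetramethyl-1,3,2-dioxaborolane | C=C[C@H](C)[C@@H](OB1OC(C)(C)C(C)(C)O1)c1cc(OC)c(OC)c(OC)c1 | intermediate
4 | (1R,2S)-2-methyl-1-(3,4,5-trimethoxyphenyl)but-3-en-1-ol | C=C[C@H](C)[C@@H](O)c1cc(OC)c(OC)c(OC)c1 | intermediate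
5 | tert-butyl(dimethyl){[(1R,2S)-2-methyl-1-(3,4,5-trimethoxyphenyl)but-3-en-1-yl]oxy}silane | C=C[C@H](C)[C@@H](O[Si](C)(C)C(C)(C)C)c1cc(OC)c(OC)c(OC)c1 | intermediate
6 | 9-[(3S,4R)-4-(tert-butyldimethylsilyloxy)-3-methyl-4-(3,4,5-trimethoxyphenyl)butyl]-9-borabicyclo[3.3.1]nonane | C12CCCC(CCC1)B2CC[C@H](C)[C@@H](O[Si](C)(C)C(C)(C)C)c1cc(OC)c(OC)c(OC)c1 | intermediate
7 | (3S,4R)-4-(tert-butyldimethylsilyloxy)-3-methyl-4-(3,4,5-trimethoxyphenyl)butan-1-ol | OCC[C@H](C)[C@@H](O[Si](C)(C)C(C)(C)C)c1cc(OC)c(OC)c(OC)c1 | intermediate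
8 | (3S,4R)-4-(tert-butyldimethylsilyloxy)-3-methyl-4-(3,4,5-trimethoxyphenyl)butanal | O=CC[C@H](C)[C@@H](O[Si](C)(C)C(C)(C)C)c1cc(OC)c(OC)c(OC)c1 | intermediate
9 | allyl bromide | C=CCBr | starting material
10 | (3S,4R)-4-(tert-butyldimethylsilyloxy)-N-cyclohexyl-3-methyl-4-(3,4,5-trimethoxyphenyl)butan-1-imine | C1CCCCC1N=CC[C@H](C)[C@@H](O[Si](C)(C)C(C)(C)C)c1cc(OC)c(OC)c(OC)c1 | intermediate
11 | (3S,4R)-2-allyl-4-(tert-butyldimethylsilyloxy)-N-cyclohexyl-3-methyl-4-(3,4,5-trimethoxyphenyl)butan-1-imine (both C2 epimers) | C=CCC(C=NC1CCCCC1)[C@H](C)[C@@H](O[Si](C)(C)C(C)(C)C)c1cc(OC)c(OC)c(OC)c1 | intermediate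
12 | (3S,4R)-2-allyl-4-(tert-butyldimethylsilyloxy)-3-methyl-4-(3,4,5-trimethoxyphenyl)butanal (both C2 epimers) | C=CCC(C=O)[C@H](C)[C@@H](O[Si](C)(C)C(C)(C)C)c1cc(OC)c(OC)c(OC)c1 | intermediate
13 | methoxyacetyl chloride | COCC(=O)Cl | starting material
14 | 1,1-dimethoxyethene (ketene dimethyl acetal) | C=C(OC)OC | starting material
15 | 1,4,4-trimethoxybut-3-en-2-one | COCC(=O)C=C(OC)OC | intermediate
16 | 1-[(1E)-2-[(1R,2S)-1-(tert-butyldimethylsilyloxy)-1-(3,4,5-trimethoxyphenyl)propan-2-yl]penta-1,4-dien-1-yl]pyrrolidine | C=CC/C(=C\N1CCCC1)[C@H](C)[C@@H](O[Si](C)(C)C(C)(C)C)c1cc(OC)c(OC)c(OC)c1 | intermediate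
17 | 1,1,4-trimethoxy-3-(trimethylsilyloxy)but-2-en-1-ylium triflate (O-silylated 15) | COCC(O[Si](C)(C)C)=CC(OC)=[O+]C.[O-]S(=O)(=O)C(F)(F)F | intermediate
18 | 1-{(2S)-2-allyl-2-[(1R,2S)-1-(tert-butyldimethylsilyloxy)-1-(3,4,5-trimethoxyphenyl)propan-2-yl]-3,6-dimethoxy-5-oxohex-3-en-1-ylidene}pyrrolidinium triflate (E/Z at C7=C7a) | C=CC[C@@](C=[N+]1CCCC1)([C@H](C)[C@@H](O[Si](C)(C)C(C)(C)C)c1cc(OC)c(OC)c(OC)c1)C(OC)=CC(=O)COC.[O-]S(=O)(=O)C(F)(F)F | intermediate
19 | (2R)-2-allyl-2-[(1R,2S)-1-(tert-butyldimethylsilyloxy)-1-(3,4,5-trimethoxyphenyl)propan-2-yl]-3,6-dimethoxy-5-oxohex-3-enal (E/Z at C7=C7a) | C=CC[C@@](C=O)([C@H](C)[C@@H](O[Si](C)(C)C(C)(C)C)c1cc(OC)c(OC)c(OC)c1)C(OC)=CC(=O)COC | intermediate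
20 | (4S)-4-allyl-4-[(1R,2S)-1-(tert-butyldimethylsilyloxy)-1-(3,4,5-trimethoxyphenyl)propan-2-yl]-2,5-dimethoxycyclohexa-2,5-dien-1-one | C=CC[C@]1([C@H](C)[C@@H](O[Si](C)(C)C(C)(C)C)c2cc(OC)c(OC)c(OC)c2)C=C(OC)C(=O)C=C1OC | intermediate
21 | (4S)-4-allyl-4-[(1R,2S)-1-hydroxy-1-(3,4,5-trimethoxyphenyl)propan-2-yl]-2,5-dimethoxycyclohexa-2,5-dien-1-one | C=CC[C@]1([C@H](C)[C@@H](O)c2cc(OC)c(OC)c(OC)c2)C=C(OC)C(=O)C=C1OC | intermediate
22 | (2R,3S,3aS)-3a-allyl-5-methoxy-3-methyl-2-(3,4,5-trimethoxyphenyl)-3,3a-dihydro-1-benzofuran-6(2H)-one | C=CC[C@]12C=C(OC)C(=O)C=C1O[C@@H](c1cc(OC)c(OC)c(OC)c1)[C@H]2C | target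

Total step count: 9. Longest linear sequence: 8 (steps 1–5 and 7–9; step 6 is a one-step side branch).

**Steps most likely to fail**

Step 7 (the labelled step). Several processes may defeat it:
- Bond formation between two fully substituted carbons may be outrun by N-silylation or N-methylation of the enamine.
- The activated acceptor may collapse to the β-keto ester.
- The formyl group may be lost before the ring closes.
- Facial discrimination at C3a may be low.

The fallback uses known chemistry only, sets out from 12 and 13, and returns at 22. Stille acylation of 13 with tributyl(vinyl)stannane gives 1-methoxybut-3-en-2-one F1. The classical Stork enamine Robinson annulation of 12 (through 16) with this unhindered vinyl ketone, finished in hot acetate buffer, gives the 4,4-disubstituted 2-methoxycyclohex-2-enone F2. Deprotonation at C7 with LiHMDS and Mukaiyama dehydrogenation with N-tert-butylbenzenesulfinimidoyl chloride gives the cross-conjugated 2-methoxydienone F3. TBAF liberates the hydroxy dienone F4, which adds in a 5-exo-trig oxa-Michael reaction to the unsubstituted, more electrophilic enone arm at C7a and gives the cis-fused tetrahydrobenzofuranone F5. Soft enolisation (TMSOTf, Et3N) gives the silyl enol ether F6, and Saegusa–Ito oxidation with Pd(OAc)2 restores C7=C7a, which is 22.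

Step 6. Chloride may dealkylate the dialkoxycarbenium intermediate to the β-keto ester. The base may convert 13 into methoxyketene, which then oligomerises. The acylketene acetal may hydrolyse during isolation. The fallback sets out from 13 and returns at 15. Amidation with N,O-dimethylhydroxylamine hydrochloride and Et3N gives the Weinreb amide N,2-dimethoxy-N-methylacetamide F7. Lithium ethoxyacetylide (ethoxyacetylene, n-BuLi, THF, −78 °C) converts it into 4-ethoxy-1-methoxybut-3-yn-2-one F8. NaOMe-catalysed conjugate addition of methanol gives the mixed ketene acetal 4-ethoxy-1,4-dimethoxybut-3-en-2-one F9. In the same methanolic solution this exchanges ethoxide for methoxide by addition–elimination and so becomes 15.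

Step 5. Proton transfer between the aza-enolate and the product imine may lead to double allylation. The aldimine may self-condense, and hydrolysis of the hindered imine may stall. The fallback moves the alkylation to the ester oxidation level; it sets out from 7 and returns at 12. TEMPO/PhI(OAc)2 in aqueous MeCN gives the butanoic acid F10, and MeI/K2CO3 gives the methyl ester F11. Ester enolate alkylation (LDA, then 9, THF, −78 °C) gives the α-allyl ester F12, and DIBAL-H in CH2Cl2 at −78 °C reduces it to 12.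

**Further compounds**
F1 | step 7 | 1-methoxybut-3-en-2-one | C=CC(=O)COC
F2 | step 7 | (4R)-4-allyl-4-[(1R,2S)-1-(tert-butyldimethylsilyloxy)-1-(3,4,5-trimethoxyphenyl)propan-2-yl]-2-methoxycyclohex-2-en-1-one | C=CC[C@]1([C@H](C)[C@@H](O[Si](C)(C)C(C)(C)C)c2cc(OC)c(OC)c(OC)c2)C=C(OC)C(=O)CC1
F3 | step 7 | (4S)-4-allyl-4-[(1R,2S)-1-(tert-butyldimethylsilyloxy)-1-(3,4,5-trimethoxyphenyl)propan-2-yl]-2-methoxycyclohexa-2,5-dien-1-one | C=CC[C@]1([C@H](C)[C@@H](O[Si](C)(C)C(C)(C)C)c2cc(OC)c(OC)c(OC)c2)C=C(OC)C(=O)C=C1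
F4 | step 7 | (4S)-4-allyl-4-[(1R,2S)-1-hydroxy-1-(3,4,5-trimethoxyphenyl)propan-2-yl]-2-methoxycyclohexa-2,5-dien-1-one | C=CC[C@]1([C@H](C)[C@@H](O)c2cc(OC)c(OC)c(OC)c2)C=C(OC)C(=O)C=C1
F5 | step 7 | (2R,3S,3aS,7aR)-3a-allyl-5-methoxy-3-methyl-2-(3,4,5-trimethoxyphenyl)-3,3a,7,7a-tetrahydro-1-benzofuran-6(2H)-one | C=CC[C@]12C=C(OC)C(=O)C[C@H]1O[C@@H](c1cc(OC)c(OC)c(OC)c1)[C@H]2C
F6 | step 7 | {[(2R,3S,3aS,7aR)-3a-allyl-5-methoxy-3-methyl-2-(3,4,5-trimethoxyphenyl)-2,3,3a,7a-tetrahydro-1-benzofuran-6-yl]oxy}trimethylsilane | C=CC[C@]12C=C(OC)C(O[Si](C)(C)C)=C[C@H]1O[C@@H](c1cc(OC)c(OC)c(OC)c1)[C@H]2C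
F7 | step 6 | N,2-dimethoxy-N-methylacetamide | COCC(=O)N(C)OC
F8 | step 6 | 4-ethoxy-1-methoxybut-3-yn-2-one | CCOC#CC(=O)COC
F9 | step 6 | 4-ethoxy-1,4-dimethoxybut-3-en-2-one | CCOC(OC)=CC(=O)COC
F10 | step 5 | (3S,4R)-4-(tert-butyldimethylsilyloxy)-3-methyl-4-(3,4,5-trimethoxyphenyl)butanoic acid | OC(=O)C[C@H](C)[C@@H](O[Si](C)(C)C(C)(C)C)c1cc(OC)c(OC)c(OC)c1
F11 | step 5 | methyl (3S,4R)-4-(tert-butyldimethylsilyloxy)-3-methyl-4-(3,4,5-trimethoxyphenyl)butanoate | COC(=O)C[C@H](C)[C@@H](O[Si](C)(C)C(C)(C)C)c1cc(OC)c(OC)c(OC)c1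
F12 | step 5 | methyl (3S,4R)-2-allyl-4-(tert-butyldimethylsilyloxy)-3-methyl-4-(3,4,5-trimethoxyphenyl)butanoate (both C2 epimers) | C=CCC(C(=O)OC)[C@H](C)[C@@H](O[Si](C)(C)C(C)(C)C)c1cc(OC)c(OC)c(OC)c1
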